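**Strategy**

Ring C (O1–C2–C3–C4–C4a–C8a) is read as a 4-aryl-β-lactone written onto an ortho-bromophenol: C2 (benzylic, oxygen-bearing) and C4 (carbonyl) are the two electrophilic carbons of an oxetan-2-one, O1 and C4a are phenol oxygen and ortho carbon. In one flask the phenoxide of bromophenol 7, which already carries the side chain, opens (R)-lactone 11 at its benzylic carbon with inversion (O1–C2, giving 2S), and bromine–lithium exchange then lets the liberated carboxylate acylate C4a (C4–C4a). The free O1 and the bromine fix the 6-alkenyl pattern; the acid-labile trioxygenated styrene, made by a Heck reaction with (S)-β-citronellene, meets only base.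

Key step: step 6

Remark on the chemistry: the quinine-derived catalyst of step 5 is assumed to give the (R)-lactone 11; if the facial sense proves opposite for this aldehyde, its pseudoenantiomer O-trimethylsilylquinidine is used under the same conditions.

**Route**

Step 1
Reactants: 1 2-iodoresorcinol (2-iodobenzene-1,3-diol)
Product: 2 2-iodo-1,3-bis(triisopropylsilyloxy)benzene
Conditions: TIPSCl (2.4 equiv), imidazole (5 equiv), DMF, rt to 40 °C
Reagents that add atoms: triisopropylsilyl chloride, CC(C)[Si](Cl)(C(C)C)C(C)C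
Why: Routine silyl ether formation on both phenols; TIPS is chosen because it blocks the neighbouring C–H bonds in step 2, resists base, and migrates to an adjacent aryllithium far more slowly than smaller silyl groups.

Step 2
Reactants: 2 2-iodo-1,3-bis(triisopropylsilyloxy)benzene
Product: 4 4-iodo-3,5-bis(triisopropylsilyloxy)phenol, via aryl pinacol boronate 3 (not isolated)
Conditions: [Ir(OMe)(cod)]2 (1.5 mol %), 4,4'-di-tert-butyl-2,2'-bipyridine (3 mol %), B2pin2 (0.6 equiv), THF, 80 °C; then 30% aq. H2O2, aq. NaOH, 0 °C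
Reagents that add atoms: hydrogen peroxide, OO (phenol oxygen of 4); bis(pinacolato)diboron, CC1(C)OB(OC1(C)C)B1OC(C)(C)C(C)(C)O1 (boron of 3 only)
Why: Sterically governed iridium-catalysed C–H borylation (Hartwig–Miyaura type) should reach only C5, the one C–H not ortho to a silyloxy group, and oxidation of the C–B bond in the same pot gives the phenol para to iodine, which this catalyst tolerates.

Step 3
Reactants: 4 4-iodo-3,5-bis(triisopropylsilyloxy)phenol
Product: 5 2-bromo-4-iodo-3,5-bis(triisopropylsilyloxy)phenol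
Conditions: NBS (1.0 equiv), iPr2NH (10 mol %), CH2Cl2, −78 to 0 °C
Reagents that add atoms: N-bromosuccinimide, O=C1CCC(=O)N1Br
Why: Phenol-directed electrophilic ortho-bromination (amine-mediated bromine delivery) at one of two equivalent ortho carbons, the para carbon being occupied by iodine and shielded by both TIPS ethers.

Step 4
Reactants: 5 2-bromo-4-iodo-3,5-bis(triisopropylsilyloxy)phenol; 6 (S)-3,7-dimethylocta-1,6-diene ((S)-β-citronellene)
Product: 7 2-bromo-4-[(1E,3S)-3,7-dimethylocta-1,6-dien-1-yl]-3,5-bis(triisopropylsilyloxy)phenol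
Conditions: Pd(OAc)2 (10 mol %), Bu4NCl (1 equiv), NaHCO3 (3 equiv), 6 (3 equiv), DMF, 80 °C
Reagents that add atoms: none
Why: Heck–Mizoroki reaction under ligand-free, ammonium chloride-promoted conditions: oxidative addition should occur at C–I and not C–Br, the aryl group adds to the terminal alkene carbon and β-hydride elimination toward the benzylic hydrogens gives the E-styrene, while the trisubstituted alkene is inert and the (S) centre of 6 is carried over untouched.

Step 5
Reactants: 8 4-(tert-butyldimethylsilyloxy)benzaldehyde; 9 acetyl chloride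
Product: 11 (R)-4-[4-(tert-butyldimethylsilyloxy)phenyl]oxetan-2-one, via ketene 10 (not isolated)
Conditions: O-trimethylsilylquinine (10 mol %), LiClO4 (1 equiv), iPr2NEt, CH2Cl2/Et2O, −78 °C, slow addition of 9
Reagents that add atoms: none
Why: Catalytic asymmetric acyl halide–aldehyde cyclocondensation (Wynberg-type formal [2+2]): ketene generated from 9 is bound by the alkaloid as a chiral ammonium enolate that adds to one face of the lithium-activated aldehyde and lactonises, so the catalyst sets C4 of the lactone.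

Step 6
Reactants: 7 2-bromo-4-[(1E,3S)-3,7-dimethylocta-1,6-dien-1-yl]-3,5-bis(triisopropylsilyloxy)phenol; 11 (R)-4-[4-(tert-butyldimethylsilyloxy)phenyl]oxetan-2-one
Product: 16 (2S)-2-[4-(tert-butyldimethylsilyloxy)phenyl]-6-[(1E,3S)-3,7-dimethylocta-1,6-dien-1-yl]-5,7-bis(triisopropylsilyloxy)chroman-4-one, via potassium phenoxide 12 (not isolated), via potassium aryloxypropanoate 13 (not isolated), via aryllithium 14 (not isolated), via ketone dialkoxide 15 (not isolated)
Conditions: KH (1.0 equiv), THF, 0 °C; 11 (1.0 equiv), 18-crown-6 (0.1 equiv), 0 °C to rt; then t-BuLi (2.1 equiv), −78 to −20 °C; sat. aq. NH4Cl, −20 °C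
Reagents that add atoms: none
Why: Phenoxide 12 attacks the benzylic C4 of β-lactone 11 in an SN2 alkyl–oxygen ring opening (O1–C2 formed, carboxylate 13 released), t-BuLi then exchanges the bromine ortho to the new ether for lithium (14), and this aryllithium adds to the tethered carboxylate to give dialkoxide 15, which collapses to the C4 ketone only on the cold quench (C4–C4a formed). The closest known reactions are the opening of β-lactones by phenoxides to 3-aryloxypropanoates and the Parham cyclisation of (2-bromoaryl)-tethered carboxylates to cyclic ketones, here run in one flask. Ring C is the only ring closed, by a 6-exo-trig addition of the aryl carbanion (C4a) to the carboxylate carbon (C4). C2 is set by inversion at the (R)-configured lactone carbon and should come out (S); because no enolisable ketone exists before the quench it cannot be lost by retro-oxa-Michael opening, and the side-chain centre is not involved. The step needs attack at the lactone C–O carbon rather than the acyl carbon (acyl attack is reversible, carboxylate formation is not) and halogen exchange rather than deprotonation or addition to the styrene (bromine–lithium exchange at −78 °C is the fastest process available). The 6-alkenyl and not the 8-alkenyl flavanone must form, and this is fixed by the substrate, in which O1 is the only free oxygen and bromine marks the one ortho carbon, while the TIPS ethers resist migration to the aryllithium and the acid-labile styrene meets only base.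

Step 7
Reactants: 16 (2S)-2-[4-(tert-butyldimethylsilyloxy)phenyl]-6-[(1E,3S)-3,7-dimethylocta-1,6-dien-1-yl]-5,7-bis(triisopropylsilyloxy)chroman-4-one
Product: 17 (2S)-5,7-dihydroxy-2-(4-hydroxyphenyl)-6-[(1E,3S)-3,7-dimethylocta-1,6-dien-1-yl]chroman-4-one
Conditions: TBAF (3.3 equiv), AcOH (3.5 equiv), THF, 0 °C
Reagents that add atoms: none
Why: Fluoride-mediated cleavage of the three aryl silyl ethers, buffered with acetic acid so that no free phenoxide can open ring C (which would racemise C2) and no strong acid can protonate the hydroxystyrene.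

**Compound list**

1 | 2-iodoresorcinol | Oc1cccc(O)c1I | starting material
2 | 2-iodo-1,3-bis(triisopropylsilyloxy)benzene | CC(C)[Si](Oc1cccc(O[Si](C(C)C)(C(C)C)C(C)C)c1I)(C(C)C)C(C)C | intermediate
3 | 2-[4-iodo-3,5-bis(triisopropylsilyloxy)phenyl]-4,4,5,5-tetramethyl-1,3,2-dioxaborolane | CC(C)[Si](Oc1cc(B2OC(C)(C)C(C)(C)O2)cc(O[Si](C(C)C)(C(C)C)C(C)C)c1I)(C(C)C)C(C)C | intermediate (not isolated)
4 | 4-iodo-3,5-bis(triisopropylsilyloxy)phenol | CC(C)[Si](Oc1cc(O)cc(O[Si](C(C)C)(C(C)C)C(C)C)c1I)(C(C)C)C(C)C | intermediate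
5 | 2-bromo-4-iodo-3,5-bis(triisopropylsilyloxy)phenol | Oc1cc(O[Si](C(C)C)(C(C)C)C(C)C)c(I)c(O[Si](C(C)C)(C(C)C)C(C)C)c1Br | intermediate
6 | (S)-3,7-dimethylocta-1,6-diene | CC(C)=CCC[C@H](C)C=C | starting material
7 | 2-bromo-4-[(1E,3S)-3,7-dimethylocta-1,6-dien-1-yl]-3,5-bis(triisopropylsilyloxy)phenol | CC(C)=CCC[C@H](C)/C=C/c1c(O[Si](C(C)C)(C(C)C)C(C)C)cc(O)c(Br)c1O[Si](C(C)C)(C(C)C)C(C)C | intermediate
8 | 4-(tert-butyldimethylsilyloxy)benzaldehyde | CC(C)(C)[Si](C)(C)Oc1ccc(C=O)cc1 | starting material
9 | acetyl chloride | CC(Cl)=O | starting material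
10 | ketene | C=C=O | intermediate (not isolated)
11 | (R)-4-[4-(tert-butyldimethylsilyloxy)phenyl]oxetan-2-one | O=C1C[C@H](c2ccc(O[Si](C)(C)C(C)(C)C)cc2)O1 | intermediate
12 | potassium 2-bromo-4-[(1E,3S)-3,7-dimethylocta-1,6-dien-1-yl]-3,5-bis(triisopropylsilyloxy)phenoxide | CC(C)=CCC[C@H](C)/C=C/c1c(O[Si](C(C)C)(C(C)C)C(C)C)cc([O-])c(Br)c1O[Si](C(C)C)(C(C)C)C(C)C.[K+] | intermediate (not isolated)
13 | potassium (3S)-3-{2-bromo-4-[(1E,3S)-3,7-dimethylocta-1,6-dien-1-yl]-3,5-bis(triisopropylsilyloxy)phenoxy}-3-[4-(tert-butyldimethylsilyloxy)phenyl]propanoate | CC(C)=CCC[C@H](C)/C=C/c1c(O[Si](C(C)C)(C(C)C)C(C)C)cc(O[C@@H](CC(=O)[O-])c2ccc(O[Si](C)(C)C(C)(C)C)cc2)c(Br)c1O[Si](C(C)C)(C(C)C)C(C)C.[K+] | intermediate (not isolated)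
14 | ortho-lithiated form of 13 (aryllithium, lithium in place of bromine) | CC(C)=CCC[C@H](C)/C=C/c1c(O[Si](C(C)C)(C(C)C)C(C)C)cc(O[C@@H](CC(=O)[O-])c2ccc(O[Si](C)(C)C(C)(C)C)cc2)c([Li])c1O[Si](C(C)C)(C(C)C)C(C)C.[K+] | intermediate (not isolated)
15 | lithium potassium (2S)-chroman-4,4-diolate of 16 (tetrahedral adduct at C4) | CC(C)=CCC[C@H](C)/C=C/c1c(O[Si](C(C)C)(C(C)C)C(C)C)cc2c(c1O[Si](C(C)C)(C(C)C)C(C)C)C([O-])([O-])C[C@@H](c1ccc(O[Si](C)(C)C(C)(C)C)cc1)O2.[Li+].[K+] | intermediate (not isolated)
16 | (2S)-2-[4-(tert-butyldimethylsilyloxy)phenyl]-6-[(1E,3S)-3,7-dimethylocta-1,6-dien-1-yl]-5,7-bis(triisopropylsilyloxy)chroman-4-one | CC(C)=CCC[C@H](C)/C=C/c1c(O[Si](C(C)C)(C(C)C)C(C)C)cc2c(c1O[Si](C(C)C)(C(C)C)C(C)C)C(=O)C[C@@H](c1ccc(O[Si](C)(C)C(C)(C)C)cc1)O2 | intermediate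
17 | (2S)-5,7-dihydroxy-2-(4-hydroxyphenyl)-6-[(1E,3S)-3,7-dimethylocta-1,6-dien-1-yl]chroman-4-one | CC(C)=CCC[C@H](C)/C=C/c1c(O)cc2c(c1O)C(=O)C[C@@H](c1ccc(O)cc1)O2 | target

**Step count and risks**

Total steps: 7. Longest linear sequence: 6 steps (1, 2, 3, 4, 6, 7).

Steps most likely to fail:

1. Step 6 (key step). In the first stage the ambident phenoxide may alkylate at ring carbon, or act as a base and open the lactone by elimination, and partial ionisation at the benzylic carbon would erode C2. In the second stage, if addition to the carboxylate is slow, proton transfer from C3 to the aryllithium followed by loss of aryloxide, or silyl migration, may take over. Fallback, setting out from 7 and 11 and returning at 16: lactone 11 is opened at the acyl carbon with MeNH(OMe)·HCl/Me2AlCl (CH2Cl2, −20 °C) to give, with retention, (3R)-3-hydroxy-N-methoxy-N-methyl-3-[4-(tert-butyldimethylsilyloxy)phenyl]propanamide F1. Mitsunobu etherification of F1 with phenol 7 (PPh3, DIAD, toluene, 0 °C) forms O1–C2 with inversion and gives the (3S)-aryl ether Weinreb amide F2. Treatment with t-BuLi (2 equiv, THF, −78 °C) then closes C4–C4a by Parham cyclisation onto the Weinreb amide, whose chelated adduct releases ketone 16 only on quench.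

2. Step 4. Insertion at the doubly ortho-substituted arylpalladium may be slow and end in reduction of the C–I bond. Re-addition of palladium hydride may move the double bond toward C3 of the side chain and erode that centre, and some arylation at the internal alkene carbon may occur. Fallback, setting out from 5 and returning at 7: (S)-citronellal (CC(C)=CCC[C@H](C)CC=O) is condensed with tosylhydrazide (MeOH, rt) to (S)-citronellal N-tosylhydrazone F3. Barluenga coupling of F3 with 5 (Pd2(dba)3, XPhos, LiOtBu, 1,4-dioxane, 80 °C, C–I reacting before C–Br) passes through a palladium carbene, aryl migration and β-hydride elimination from the only adjacent CH2, so the double bond can form only between C1 and C2 of the side chain.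

3. Step 5. The electron-rich aldehyde may turn over slowly, the facial selectivity may be insufficient, and the para-silyloxyphenyl lactone may ionise and lose CO2 on the Lewis acid or during isolation. Fallback, setting out from 8 and returning at 11: Roskamp homologation of 8 with ethyl diazoacetate (SnCl2 cat., CH2Cl2) gives ethyl 3-[4-(tert-butyldimethylsilyloxy)phenyl]-3-oxopropanoate F4. Noyori–Ikariya transfer hydrogenation (RuCl[(R,R)-TsDPEN](p-cymene), HCO2H/Et3N) gives ethyl (3R)-3-hydroxy-3-[4-(tert-butyldimethylsilyloxy)phenyl]propanoate F5. Neutral ester cleavage with Me3SnOH (1,2-dichloroethane, 70 °C) gives (3R)-3-hydroxy-3-[4-(tert-butyldimethylsilyloxy)phenyl]propanoic acid F6. Carboxyl activation with PhSO2Cl in pyridine at 0 °C closes the lactone with retention to 11.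

**Further compounds**

F1 | step 6 | (3R)-3-hydroxy-N-methoxy-N-methyl-3-[4-(tert-butyldimethylsilyloxy)phenyl]propanamide | CON(C)C(=O)C[C@@H](O)c1ccc(O[Si](C)(C)C(C)(C)C)cc1
F2 | step 6 | (3S)-3-{2-bromo-4-[(1E,3S)-3,7-dimethylocta-1,6-dien-1-yl]-3,5-bis(triisopropylsilyloxy)phenoxy}-N-methoxy-N-methyl-3-[4-(tert-butyldimethylsilyloxy)phenyl]propanamide | CC(C)=CCC[C@H](C)/C=C/c1c(O[Si](C(C)C)(C(C)C)C(C)C)cc(O[C@@H](CC(=O)N(C)OC)c2ccc(O[Si](C)(C)C(C)(C)C)cc2)c(Br)c1O[Si](C(C)C)(C(C)C)C(C)C
F3 | step 4 | (S)-citronellal N-tosylhydrazone | CC(C)=CCC[C@H](C)CC=NNS(=O)(=O)c1ccc(C)cc1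
F4 | step 5 | ethyl 3-[4-(tert-butyldimethylsilyloxy)phenyl]-3-oxopropanoate | CCOC(=O)CC(=O)c1ccc(O[Si](C)(C)C(C)(C)C)cc1
F5 | step 5 | ethyl (3R)-3-hydroxy-3-[4-(tert-butyldimethylsilyloxy)phenyl]propanoate | CCOC(=O)C[C@H](c1ccc(O[Si](C)(C)C(C)(C)C)cc1)O
F6 | step 5 | (3R)-3-hydroxy-3-[4-(tert-butyldimethylsilyloxy)phenyl]propanoic acid | OC(=O)C[C@H](c1ccc(O[Si](C)(C)C(C)(C)C)cc1)O
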